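in all of them: reagent in the second phase 2.25 M

| flask | substrate | remark | time | volume of the second phase over the first |
|---|---|---|---|---|
| west | 2.1 M | run made earlier |  |  |
| flask | 1.5 M |  | 15 min | 1.0 |

- west (time / min: target / %, substrate / %): 0.833: 31.2, 69.4; 2.50: 55.0, 41.2; 4.00: 62.2, 32.1; 6.00: 61.2, 28.8; 10.0: 58.4, 22.6; 12.0: 57.8, 19.9; 15.0: 56.1, 19.9

(each reading ± 1 percentage point)

- amounts and yields of target count product in the second phase too
- in the second phase: reagent in the second phase, product in the second phase; everything else is in the first
- charges count per volume of the first phase; a concentration in a rate is the amount of a species over the volume of its own phase; every rate counts per litre of the first phase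
- the earlier runs hold the two phases in the same ratio of volumes as the flask asked about

1. amount of target and product in the second phase together at 15 min, in percent of the substrate charged
2. part of the substrate charged that has reacted at 15 min

1. Target is what the next flask is charged for. The west run ends at 56.1% of target with 19.9% of substrate left at 15.0 min. The decision is whether charging 1.5 M of substrate instead of 2.1 M, with the same reagent, raises both the target and the share of substrate reacted.

2. Let S be substrate left and R the reagent charge minus substrate reacted. Let D be the charged excess of reagent over substrate. With rate k_e·S·R, R/S grows by the factor exp(k_e·D·t).

3. In the west run, S is 0.418 M and R is 0.568 M, so R/S has grown by 1.27. This gives the apparent second-order constant at 15.0 min, k_e = 0.106 /M/min, a reading with its scatter.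

4. Substrate, the limiting reagent by charge, is the small remainder to reckon. By this reckoning, R/S in the flask grows by 3.28, which puts the substrate left at 12.7% and the substrate reacted at 87.3%.

5. By its last readings, the west run kept 70.0% of its reacted substrate as target. Applied to the flask, that gives 61.1%, above the west run's yield. The lower charge is taken.

The forecast reads 54% (46% to 63%) and 91% (84% to 96%), holding that “reagent is nearly exhausted, which explains the stall”.

The flask gives 59.6% of target and product in the second phase together, and 87.7% of its substrate has reacted.

    reagent in the reaction phase ⇌ reagent in the second phase, rate k1*([reagent in the reaction phase] - [reagent in the second phase]/K1) per volume of the first phase (partition coefficient = 0.380, kL = 1.80 /min)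
    substrate + reagent in the reaction phase ⇌ target (K = 6.30 /M, k = 0.440 /M/min)
    target ⇌ product in the second phase, rate k3*([target] - [product in the second phase]/K3) per volume of the first phase (partition coefficient = 4.20, kL = 0.0310 /min)
    target → decomposed product (k = 0.0250 /min)
    reagent in the reaction phase + target → over-reaction product (k = 0.0180 /M/min)

The flask holds 12% of substrate at 15.0 min, against 12.7% reckoned with k_e. At that time its reaction-phase target is made at 0.186 of the rate at which it is used up, each step taken net and going into its other forms counted as use, while target and product in the second phase together have gone from 66.4% at 3.75 min to 59.6%. A neighbour flask charged with 0.60 M of substrate, reckoned with the same k_e, keeps 5.47% of its substrate, and it holds 5.6%.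

(The readings stem from a simulated flask on assumed constants; noise was put on by code.)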